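**Plan** (isochromene numbering: O2, C1, C3, C4, C4a, C5–C8, C8a; ring A = carbocycle C4a–C8a, ring B = pyran)
- Feature used: C7 in ring A is a tertiary α-ketol carbon (O, CH3) between the C6 and C8 carbonyls, the pattern left when an acyl anion at C6 adds to the ketone C7 of a 1,2-diketone carried on C8a.
- Cuts, in retrosynthetic order: the C7–O ester bond; the C6–C7 bond of ring A; C8a–C8 and C8–C7 (CO inserted between a pyranyl triflate and a 1-ethoxyvinyl group); C4a=C5 (ethynyl addition to a 4-pyranone carbonyl); the side-chain C=C (Wittig).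
- Forward: ring B is bought as kojic acid; its enolic OH becomes the triflate at C8a and its CH2OH the (E)-acrylate at C3. Ethynyl addition and a Meyer–Schuster shift turn C4a=O into C4a=C5H–C6HO, and carbonylative Stille coupling with hydrolysis adds the C8/C7 diketone.
- Ring A is closed last by a carbene-catalysed crossed benzoin reaction; the new tertiary alcohol is esterified with bis-MOM-orsellinoyl fluoride, and acid removes the MOM and tert-butyl groups.
- Stereochemistry: the only stereocentre, C7 (R), is set in the benzoin step by a chiral aminoindanol-derived triazolium carbene; the side-chain alkene is E from the stabilised ylide.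

Key step: step 5

Assumption: the (5aS,10bR) antipode of the aminoindanol-derived triazolium salt is taken to direct the acyl anion to the Re face of the C7 carbonyl; if a first trial shows the opposite sense, the commercially available (5aR,10bS) salt is used with nothing else changed.

Step 1
Reactants: 1 kojic acid (5-hydroxy-2-(hydroxymethyl)-4H-pyran-4-one)
Product: 2 6-(hydroxymethyl)-4-oxo-4H-pyran-3-yl trifluoromethanesulfonate
Conditions: PhNTf2, Et3N, DMF, 0 °C to rt
Reagents that add atoms: N-phenyl-bis(trifluoromethanesulfonimide), O=S(=O)(N(c1ccccc1)S(=O)(=O)C(F)(F)F)C(F)(F)F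
Why: The enolic 5-hydroxyl is far more acidic than the primary alcohol and should be sulfonylated selectively by the mild triflyl donor under amine base, a chemoselective O-triflation that marks the future C8a for cross-coupling.

Step 2
Reactants: 2 6-(hydroxymethyl)-4-oxo-4H-pyran-3-yl trifluoromethanesulfonate; 3 tert-butyl (triphenylphosphoranylidene)acetate
Product: 5 tert-butyl (E)-3-[4-oxo-5-(trifluoromethylsulfonyloxy)-4H-pyran-2-yl]prop-2-enoate, via pyranone aldehyde 4 (not isolated)
Conditions: activated MnO2, ylide 3, CH2Cl2/THF, rt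
Reagents that add atoms: none
Why: MnO2 should oxidise the allylic-type hydroxymethyl group to the aldehyde, which is trapped in the same flask by the stabilised ylide in an E-selective Wittig olefination, so the electrophilic aldehyde need not be isolated.

Step 3
Reactants: 5 tert-butyl (E)-3-[4-oxo-5-(trifluoromethylsulfonyloxy)-4H-pyran-2-yl]prop-2-enoate; 6 ethynylmagnesium bromide
Product: 8 tert-butyl (E)-3-[(4Z)-4-(2-oxoethylidene)-5-(trifluoromethylsulfonyloxy)-4H-pyran-2-yl]prop-2-enoate, via ethynyl carbinol 7 (not isolated)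
Conditions: HC≡CMgBr, LaCl3·2LiCl (0.3 equiv), THF, −40 to 0 °C; then 1 M HCl (aq), THF, rt
Reagents that add atoms: water, O
Why: The lanthanum-activated alkynyl Grignard reagent should add 1,2 to the pyranone carbonyl while sparing the tert-butyl ester, and aqueous acid then ionises the tertiary carbinol to a 4-ethynylpyrylium ion that takes up water at the alkyne terminus, a Meyer–Schuster rearrangement to the conjugated aldehyde in which no stereocentre remains and the exocyclic alkene geometry is mobile.

Step 4
Reactants: 8 tert-butyl (E)-3-[(4Z)-4-(2-oxoethylidene)-5-(trifluoromethylsulfonyloxy)-4H-pyran-2-yl]prop-2-enoate; 9 tributyl(1-ethoxyvinyl)stannane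
Product: 11 tert-butyl (E)-3-[(4Z)-5-(2-oxopropanoyl)-4-(2-oxoethylidene)-4H-pyran-2-yl]prop-2-enoate, via ethoxy enone 10 (not isolated)
Conditions: Pd(PPh3)4 (5 mol %), LiCl, CO (3 atm), THF, 50 °C; then 2 M HCl (aq), THF, rt
Reagents that add atoms: carbon monoxide, [C-]#[O+]; water, O
Why: Oxidative addition of zerovalent palladium into the enol triflate, CO insertion and transfer of the 1-ethoxyvinyl group from tin (carbonylative Stille coupling) should give a 2-ethoxy enone, a masked 1,2-diketone that dilute acid unmasks by enol ether hydrolysis, so that no oxidant meets the electron-rich pyranylidene.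

Step 5
Reactants: 11 tert-butyl (E)-3-[(4Z)-5-(2-oxopropanoyl)-4-(2-oxoethylidene)-4H-pyran-2-yl]prop-2-enoate
Product: 12 tert-butyl (E)-3-[(7R)-7-hydroxy-7-methyl-6,8-dioxo-7,8-dihydro-6H-isochromen-3-yl]prop-2-enoate
Conditions: (5aS,10bR)-2-(pentafluorophenyl)-5a,10b-dihydro-4H,6H-indeno[2,1-b][1,2,4]triazolo[4,3-d][1,4]oxazin-2-ium tetrafluoroborate (15 mol %), iPr2NEt (15 mol %), toluene, rt
Reagents that add atoms: none
Why: Deprotonation of the triazolium salt gives the carbene, which adds to the C6 aldehyde; proton transfer forms the hydroxy-enamine (Breslow intermediate) whose nucleophilic C6 attacks the C7 ketone, and collapse of the adduct expels the carbene to leave the C6 ketone beside the tertiary C7 alcohol. The closest known reaction type is the enantioselective intramolecular crossed aldehyde–ketone benzoin cyclisation with chiral bicyclic triazolium salts, which delivers cyclic tertiary α-ketols. Ring A closes in a 6-exo-trig mode, the C7 carbonyl oxygen staying outside the new ring. The C7 stereocentre is controlled by the catalyst: the fused aminoindanol backbone blocks one face of the Breslow intermediate so that the C7 carbonyl should be attacked on its Re face, giving the (R)-alcohol. The step needs C7 over C8 selectivity, secured because C7 is the outer and more electrophilic carbonyl of the 1,2-diketone whereas attack at C8 would form a five-membered ring at a deactivated vinylogous ester carbonyl, and it needs acyl-anion rather than homoenolate behaviour, secured by the fully substituted β-carbon C4a. It also needs the aldehyde on the C8a side of the exocyclic alkene, a geometry that is accessible because rotation about the polarised C4a=C5 bond is facile.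

Step 6
Reactants: 13 orsellinic acid (2,4-dihydroxy-6-methylbenzoic acid)
Product: 14 methoxymethyl 2,4-bis(methoxymethoxy)-6-methylbenzoate
Conditions: NaH, MOMCl, DMF, 0 °C to rt
Reagents that add atoms: chloromethyl methyl ether, COCCl
Why: Williamson-type O-alkylation of the carboxylate and both phenoxides with MOMCl should mask all three acidic groups in one operation.

Step 7
Reactants: 14 methoxymethyl 2,4-bis(methoxymethoxy)-6-methylbenzoate
Product: 15 2,4-bis(methoxymethoxy)-6-methylbenzoic acid
Conditions: LiOH, THF/MeOH/H2O, rt; then cold 1 M HCl to pH 4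
Reagents that add atoms: lithium hydroxide, [Li+].[OH-]
Why: The acyloxymethyl ester carries a far better leaving group than an alkyl ester and should be saponified selectively at room temperature, the aryl MOM ethers being inert to hydroxide.

Step 8
Reactants: 15 2,4-bis(methoxymethoxy)-6-methylbenzoic acid
Product: 16 2,4-bis(methoxymethoxy)-6-methylbenzoyl fluoride
Conditions: cyanuric fluoride, pyridine, CH2Cl2, −10 °C to rt
Reagents that add atoms: cyanuric fluoride, Fc1nc(F)nc(F)n1
Why: Deoxyfluorination of the carboxylic acid with cyanuric fluoride should give the acyl fluoride, which, unlike the chloride, does not cyclise onto the ortho MOM ether and tolerates the acetal groups.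

Step 9
Reactants: 12 tert-butyl (E)-3-[(7R)-7-hydroxy-7-methyl-6,8-dioxo-7,8-dihydro-6H-isochromen-3-yl]prop-2-enoate; 16 2,4-bis(methoxymethoxy)-6-methylbenzoyl fluoride
Product: 17 (7R)-3-[(E)-3-tert-butoxy-3-oxoprop-1-enyl]-7-methyl-6,8-dioxo-7,8-dihydro-6H-isochromen-7-yl 2,4-bis(methoxymethoxy)-6-methylbenzoate
Conditions: DMAP (2 equiv), iPr2NEt, CH2Cl2, 0 to 40 °C
Reagents that add atoms: none
Why: DMAP-mediated acyl transfer from the small acyl fluoride is a standard solution for a doubly hindered esterification, and the C7 stereocentre is untouched because only the O–H bond reacts and the quaternary carbon cannot epimerise under mild amine base.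

Step 10
Reactants: 17 (7R)-3-[(E)-3-tert-butoxy-3-oxoprop-1-enyl]-7-methyl-6,8-dioxo-7,8-dihydro-6H-isochromen-7-yl 2,4-bis(methoxymethoxy)-6-methylbenzoate
Product: 18 mitorubrinic acid, (E)-3-[(7R)-7-(2,4-dihydroxy-6-methylbenzoyl)oxy-7-methyl-6,8-dioxo-7,8-dihydro-6H-isochromen-3-yl]prop-2-enoic acid
Conditions: TFA/CH2Cl2 (1:4), H2O (trace), 0 °C to rt
Reagents that add atoms: none
Why: Trifluoroacetic acid should cleave the tert-butyl ester by loss of the tert-butyl cation and both aryl MOM acetals by acetal solvolysis in one operation, conditions under which the azaphilone core and the tertiary ester are stable.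

**Compound list**
1 | kojic acid, 5-hydroxy-2-(hydroxymethyl)-4H-pyran-4-one | O=c1cc(CO)occ1O | starting material
2 | 6-(hydroxymethyl)-4-oxo-4H-pyran-3-yl trifluoromethanesulfonate | O=c1cc(CO)occ1OS(=O)(=O)C(F)(F)F | intermediate
3 | tert-butyl (triphenylphosphoranylidene)acetate | CC(C)(C)OC(=O)C=P(c1ccccc1)(c1ccccc1)c1ccccc1 | starting material
4 | 6-formyl-4-oxo-4H-pyran-3-yl trifluoromethanesulfonate (not isolated) | O=Cc1cc(=O)c(OS(=O)(=O)C(F)(F)F)co1 | intermediate
5 | tert-butyl (E)-3-[4-oxo-5-(trifluoromethylsulfonyloxy)-4H-pyran-2-yl]prop-2-enoate | CC(C)(C)OC(=O)/C=C/c1cc(=O)c(OS(=O)(=O)C(F)(F)F)co1 | intermediate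
6 | ethynylmagnesium bromide | C#C[Mg]Br | starting material
7 | tert-butyl (E)-3-[4-ethynyl-4-hydroxy-5-(trifluoromethylsulfonyloxy)-4H-pyran-2-yl]prop-2-enoate (racemic carbinol, not isolated) | CC(C)(C)OC(=O)/C=C/C1=CC(O)(C#C)C(OS(=O)(=O)C(F)(F)F)=CO1 | intermediate
8 | tert-butyl (E)-3-[(4Z)-4-(2-oxoethylidene)-5-(trifluoromethylsulfonyloxy)-4H-pyran-2-yl]prop-2-enoate (drawn as 4Z; the exocyclic alkene equilibrates) | O=C/C=C1/C=C(/C=C/C(=O)OC(C)(C)C)OC=C1OS(=O)(=O)C(F)(F)F | intermediate
9 | tributyl(1-ethoxyvinyl)stannane | CCCC[Sn](CCCC)(CCCC)C(=C)OCC | starting material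
10 | tert-butyl (E)-3-[(4Z)-5-(2-ethoxyprop-2-enoyl)-4-(2-oxoethylidene)-4H-pyran-2-yl]prop-2-enoate (not isolated) | O=C/C=C1/C=C(/C=C/C(=O)OC(C)(C)C)OC=C1C(=O)C(=C)OCC | intermediate
11 | tert-butyl (E)-3-[(4Z)-5-(2-oxopropanoyl)-4-(2-oxoethylidene)-4H-pyran-2-yl]prop-2-enoate | O=C/C=C1/C=C(/C=C/C(=O)OC(C)(C)C)OC=C1C(=O)C(C)=O | intermediate
12 | tert-butyl (E)-3-[(7R)-7-hydroxy-7-methyl-6,8-dioxo-7,8-dihydro-6H-isochromen-3-yl]prop-2-enoate | O[C@]1(C)C(=O)C=C2C=C(/C=C/C(=O)OC(C)(C)C)OC=C2C1=O | intermediate
13 | orsellinic acid, 2,4-dihydroxy-6-methylbenzoic acid | Cc1cc(O)cc(O)c1C(=O)O | starting material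
14 | methoxymethyl 2,4-bis(methoxymethoxy)-6-methylbenzoate | Cc1cc(OCOC)cc(OCOC)c1C(=O)OCOC | intermediate
15 | 2,4-bis(methoxymethoxy)-6-methylbenzoic acid | Cc1cc(OCOC)cc(OCOC)c1C(=O)O | intermediate
16 | 2,4-bis(methoxymethoxy)-6-methylbenzoyl fluoride | Cc1cc(OCOC)cc(OCOC)c1C(F)=O | intermediate
17 | (7R)-3-[(E)-3-tert-butoxy-3-oxoprop-1-enyl]-7-methyl-6,8-dioxo-7,8-dihydro-6H-isochromen-7-yl 2,4-bis(methoxymethoxy)-6-methylbenzoate | Cc1cc(OCOC)cc(OCOC)c1C(=O)O[C@]1(C)C(=O)C=C2C=C(/C=C/C(=O)OC(C)(C)C)OC=C2C1=O | intermediate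
18 | mitorubrinic acid, (E)-3-[(7R)-7-(2,4-dihydroxy-6-methylbenzoyl)oxy-7-methyl-6,8-dioxo-7,8-dihydro-6H-isochromen-3-yl]prop-2-enoic acid | Cc1cc(O)cc(O)c1C(=O)O[C@]1(C)C(=O)C=C2C=C(/C=C/C(=O)O)OC=C2C1=O | target

**Step count**
Total: 10 steps. Longest linear sequence: 7 steps (1, 2, 3, 4, 5, 9, 10); the acyl fluoride branch (6–8) is 3 steps.

**Steps most likely to fail**

Step 3. The triflyl group may be transferred from the enol oxygen to the neighbouring tertiary alkoxide, or water may add to a ring α-carbon of the transient pyrylium ion and open the ring before the alkyne is hydrated. The fallback sets out from 5 and removes the triflate before the carbonyl addition. Sonogashira coupling of 5 with propyne (PdCl2(PPh3)2, CuI, iPr2NEt, THF, rt) should give tert-butyl (E)-3-[4-oxo-5-(prop-1-ynyl)-4H-pyran-2-yl]prop-2-enoate F1. Addition of HC≡CMgBr with LaCl3·2LiCl should give the propynyl ethynyl carbinol F2, which is not isolated and on treatment with aqueous acid should rearrange to tert-butyl (E)-3-[(4Z)-4-(2-oxoethylidene)-5-(prop-1-ynyl)-4H-pyran-2-yl]prop-2-enoate F3. Wacker-type oxidation of the internal alkyne (PdBr2, CuBr2, O2, dioxane/H2O, 60 °C) then comes back to the route at 11.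

Step 4. The ethoxyvinyl group may be transferred to palladium before CO has inserted, giving direct coupling, or the stannane may be lost by protodestannylation. The fallback sets out from 8 and separates the two events. Hydroxycarbonylation of the triflate (Pd(OAc)2, dppf, CO 1 atm, KOAc, DMSO/H2O, 60 °C) should give (4Z)-6-[(E)-3-tert-butoxy-3-oxoprop-1-enyl]-4-(2-oxoethylidene)-4H-pyran-3-carboxylic acid F4. Neutral activation with 1-chloro-N,N,2-trimethylprop-1-en-1-amine in CH2Cl2 should give the corresponding acid chloride F5. Stille acylation of F5 with 9 (PdCl2(PPh3)2, toluene, 70 °C) comes back to the route at 10, which is hydrolysed to 11 as in step 4.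

Step 5. Facial discrimination at the C7 carbonyl may be poor, or enantiopurity may erode through a reversible retro-benzoin reaction. The fallback sets out from 11 and takes the stereochemistry from a resolution. Cyclisation with the achiral 2-mesityl-6,7-dihydro-5H-pyrrolo[2,1-c][1,2,4]triazol-2-ium chloride and DBU in THF should give the racemic tertiary alcohol F6. Esterification with 16 under the conditions of step 9 should give the racemic protected ester F7. Preparative HPLC on an amylose tris(3,5-dimethylphenylcarbamate) phase then separates the (7S)-ester F8 from the (7R)-ester, which comes back to the route at 17.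

Further compounds
F1 | step 3 | tert-butyl (E)-3-[4-oxo-5-(prop-1-ynyl)-4H-pyran-2-yl]prop-2-enoate | CC#Cc1coc(/C=C/C(=O)OC(C)(C)C)cc1=O
F2 | step 3 | tert-butyl (E)-3-[4-ethynyl-4-hydroxy-5-(prop-1-ynyl)-4H-pyran-2-yl]prop-2-enoate (racemic, not isolated) | CC#CC1=COC(/C=C/C(=O)OC(C)(C)C)=CC1(O)C#C
F3 | step 3 | tert-butyl (E)-3-[(4Z)-4-(2-oxoethylidene)-5-(prop-1-ynyl)-4H-pyran-2-yl]prop-2-enoate | O=C/C=C1/C=C(/C=C/C(=O)OC(C)(C)C)OC=C1C#CC
F4 | step 4 | (4Z)-6-[(E)-3-tert-butoxy-3-oxoprop-1-enyl]-4-(2-oxoethylidene)-4H-pyran-3-carboxylic acid | O=C/C=C1/C=C(/C=C/C(=O)OC(C)(C)C)OC=C1C(=O)O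
F5 | step 4 | (4Z)-6-[(E)-3-tert-butoxy-3-oxoprop-1-enyl]-4-(2-oxoethylidene)-4H-pyran-3-carbonyl chloride | O=C/C=C1/C=C(/C=C/C(=O)OC(C)(C)C)OC=C1C(Cl)=O
F6 | step 5 | racemic tert-butyl (E)-3-(7-hydroxy-7-methyl-6,8-dioxo-7,8-dihydro-6H-isochromen-3-yl)prop-2-enoate | OC1(C)C(=O)C=C2C=C(/C=C/C(=O)OC(C)(C)C)OC=C2C1=O
F7 | step 5 | racemic 3-[(E)-3-tert-butoxy-3-oxoprop-1-enyl]-7-methyl-6,8-dioxo-7,8-dihydro-6H-isochromen-7-yl 2,4-bis(methoxymethoxy)-6-methylbenzoate | Cc1cc(OCOC)cc(OCOC)c1C(=O)OC1(C)C(=O)C=C2C=C(/C=C/C(=O)OC(C)(C)C)OC=C2C1=O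
F8 | step 5 | (7S)-3-[(E)-3-tert-butoxy-3-oxoprop-1-enyl]-7-methyl-6,8-dioxo-7,8-dihydro-6H-isochromen-7-yl 2,4-bis(methoxymethoxy)-6-methylbenzoate | Cc1cc(OCOC)cc(OCOC)c1C(=O)O[C@@]1(C)C(=O)C=C2C=C(/C=C/C(=O)OC(C)(C)C)OC=C2C1=O
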